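**Strategy.** The bicyclo[3.3.1]nonane is disconnected at C1, the bridgehead that lies between the C9 and C2 carbonyls and is bonded to quaternary C8, with C7 next to it. Forward, C1 is the carbenoid carbon of a 2-diazo-1,3-dione and adds across the C7=C8 olefin of a geranyl group on C5: one operation forms C1–C7 and C1–C8, closes the cyclopropane and the five-membered ring C1–C9–C5–C6–C7, and sets C1, C7 and C8 from C5 and the (E)-olefin. SN2 opening at C7 later turns this into ring A. The precursor is (S)-6-allyl-2-diazo-6-geranyl-5-methoxycyclohex-4-ene-1,3-dione, the diazo derivative of a dearomatised, C5-quaternary phloroglucinol monomethyl ether.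

Key step: step 7

Remark: PPAP numbering is used for all bicyclic and tricyclic compounds; geranyl = (2E)-3,7-dimethylocta-2,6-dien-1-yl; 1,3-diones and the final trione are drawn as one tautomer and CIP descriptors refer to the tautomer drawn.
Remark: C5 is stereogenic only because C4 carries the enol ether and C9 the ketone; the quaternary carbon is therefore built on a symmetric dienone, where the site of allylation is not in doubt, and the enantiomers are parted once the two oxygens differ.
Remark: the C1 anion freed on opening the cyclopropane is a bridgehead anion and less stabilised than an α-sulfonyl carbanion, so C1 is prenylated by a separate bridgehead lithiation after the sulfone has been removed.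

Step 1
Reactants: 1 3,5-dimethoxyphenol
Product: 2 (3,5-dimethoxyphenoxy)tri(propan-2-yl)silane
Conditions: TIPSCl, imidazole, DMF, 25 °C
Reagents that add atoms: chlorotri(propan-2-yl)silane, CC(C)[Si](Cl)(C(C)C)C(C)C
Why: O-silylation of the phenol masks the acidic OH with a bulky, non-directing group, so that the carbon between the two methoxy groups is the site of metalation in step 2; no stereocentre is involved.

Step 2
Reactants: 2 (3,5-dimethoxyphenoxy)tri(propan-2-yl)silane, 3 geranyl bromide
Product: 6 4-geranyl-3,5-dimethoxyphenol, via aryllithium 4 (not isolated), via silyl ether 5 (not isolated)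
Conditions: n-BuLi, TMEDA, THF, 0 °C; CuBr·SMe2 (10 mol %), 3, −78 → 25 °C; then TBAF, THF, 25 °C; aq. NH4Cl
Reagents that add atoms: 3 geranyl bromide, CC(C)=CCC/C(C)=C/CBr
Why: Directed ortho-metalation between the two methoxy groups, copper-catalysed SN2 coupling of the aryllithium with the primary allylic bromide (the (E)-olefin is not touched) and fluoride cleavage of the silyl ether in the same flask should give the para-geranyl phenol.

Step 3
Reactants: 6 4-geranyl-3,5-dimethoxyphenol, 7 allyl methyl carbonate
Product: 8 4-allyl-4-geranyl-3,5-dimethoxycyclohexa-2,5-dien-1-one (achiral)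
Conditions: Pd(OAc)2 (5 mol %), PPh3 (20 mol %), Ti(OiPr)4, 4 Å MS, benzene, 50 °C
Reagents that add atoms: 7 allyl methyl carbonate, C=CCOC(=O)OC
Why: Tsuji–Trost-type dearomative C-allylation: the titanium phenoxide of a 4-alkyl-3,5-dimethoxyphenol attacks the π-allylpalladium complex through its para carbon, which is flanked by both methoxy groups, so the quaternary carbon forms on a symmetric, achiral dienone without a regiochemical or stereochemical issue.

Step 4
Reactants: 8 4-allyl-4-geranyl-3,5-dimethoxycyclohexa-2,5-dien-1-one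
Product: 9 rac-6-allyl-6-geranyl-5-methoxycyclohex-4-ene-1,3-dione (vinylogous acid)
Conditions: LiI, 2,4,6-collidine, 130 °C; then 1 M HCl
Reagents that add atoms: none
Why: Nucleophilic (SN2) demethylation of a vinylogous ester by iodide removes one of the two enantiotopic methyl groups and stops there because the vinylogous acid anion formed is no longer electrophilic; C5 becomes a stereocentre, formed as the racemate.

Step 5
Reactants: 9 rac-6-allyl-6-geranyl-5-methoxycyclohex-4-ene-1,3-dione
Product: 10 (6S)-6-allyl-6-geranyl-5-methoxycyclohex-4-ene-1,3-dione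
Conditions: preparative SFC on amylose tris(3,5-dimethylphenylcarbamate), CO2/MeOH (0.1% HCO2H), 35 °C
Reagents that add atoms: none
Why: Resolution by preparative chromatography on a chiral stationary phase separates the enantiomers of the configurationally stable quaternary centre; the (S) enantiomer, to be assigned by comparison of measured and calculated circular dichroism, is carried on.

Step 6
Reactants: 10 (6S)-6-allyl-6-geranyl-5-methoxycyclohex-4-ene-1,3-dione
Product: 11 (6S)-6-allyl-2-diazo-6-geranyl-5-methoxycyclohex-4-ene-1,3-dione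
Conditions: p-ABSA, Et3N, MeCN, 0 → 25 °C
Reagents that add atoms: 4-acetamidobenzenesulfonyl azide, CC(=O)Nc1ccc(cc1)S(=O)(=O)N=[N+]=[N-]
Why: Regitz diazo transfer from the sulfonyl azide to the triethylammonium enolate places the diazo group on C1, the only carbon flanked by two carbonyl groups (C9 and C2), and leaves C5 untouched.

Step 7
Reactants: 11 (6S)-6-allyl-2-diazo-6-geranyl-5-methoxycyclohex-4-ene-1,3-dione
Product: 12 (1S,5S,7S,8S)-5-allyl-4-methoxy-8-methyl-8-(4-methylpent-3-en-1-yl)tricyclo[3.3.1.0(1,7)]non-3-ene-2,9-dione (PPAP numbering; cyclopropane C1–C7–C8, C8 methyl cis to C6)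
Conditions: Rh2(OAc)4 (2 mol %), CH2Cl2, 40 °C, slow addition of 11
Reagents that add atoms: none
Why: Rh2(OAc)4 expels dinitrogen from the 2-diazo-1,3-dione to give an electrophilic rhodium carbenoid at C1, which adds to the proximal geranyl olefin in a concerted, asynchronous and stereospecific [2+1] step. The closest known reaction type is the dirhodium-catalysed intramolecular cyclopropanation of 2-diazo-1,3-dicarbonyl compounds and α-diazoketones with a γ,δ-olefin to bicyclo[3.1.0]hexan-2-ones. The cyclopropane (C1–C7–C8) closes by carbene transfer, and the five-membered ring C1–C9–C5–C6–C7 closes in the 5-exo sense through the C1–C7 bond, with C8 outside that ring. C1 and C7 are set by the C5 stereocentre, because the one-carbon tether from C5 reaches C1 only across the face that carries the geranyl CH2 and only a cis ring fusion is possible; C8 is set by the (E)-olefin, which keeps its methyl cis to C6. The step needs selection of the geranyl 2,3-olefin over the allyl olefin, the distal 6,7-olefin, C–H insertion and Wolff rearrangement: the trisubstituted olefin is the most nucleophilic and develops tertiary cationic character at C8, the allyl group would place that charge on a primary carbon, the distal olefin would need a nine-membered ring, and slow addition at 40 °C keeps dimerisation and thermal rearrangement down.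

Step 8
Reactants: 12 5-allyl cyclopropane, 13 2-methyl-2-butene
Product: 14 (1S,5S,7S,8S)-4-methoxy-8-methyl-5-(3-methylbut-2-en-1-yl)-8-(4-methylpent-3-en-1-yl)tricyclo[3.3.1.0(1,7)]non-3-ene-2,9-dione (PPAP numbering)
Conditions: second-generation Hoveyda–Grubbs catalyst RuCl2(H2IMes)(=CH-C6H4-2-Oi-Pr) (5 mol %), 13/CH2Cl2, 40 °C
Reagents that add atoms: 13 2-methyl-2-butene, CC=C(C)C
Why: Olefin cross-metathesis with excess 2-methyl-2-butene turns the only monosubstituted olefin into a prenyl group; the trisubstituted side-chain olefin does not enter productive metathesis and a phosphine-free catalyst avoids nucleophilic attack on the activated cyclopropane.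

Step 9
Reactants: 3 geranyl bromide, 15 sodium benzenesulfinate
Product: 16 geranyl phenyl sulfone, {[(2E)-3,7-dimethylocta-2,6-dien-1-yl]sulfonyl}benzene
Conditions: DMF, 25 °C
Reagents that add atoms: 15 sodium benzenesulfinate, [Na+].[O-]S(=O)c1ccccc1
Why: SN2 S-alkylation of the sulfinate at the primary allylic carbon gives the allylic sulfone with the (E)-olefin retained.

Step 10
Reactants: 14 5-prenyl cyclopropane, 16 geranyl phenyl sulfone
Product: 18 (1R,5S,7R,8R)-7-[(2E)-3,7-dimethyl-1-(phenylsulfonyl)octa-2,6-dien-1-yl]-4-methoxy-8-methyl-5-(3-methylbut-2-en-1-yl)-8-(4-methylpent-3-en-1-yl)bicyclo[3.3.1]non-3-ene-2,9-dione (both epimers at the sulfone carbon), via lithiated sulfone 17 (not isolated)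
Conditions: 16, n-BuLi, THF, −78 °C; DMPU; 14, −78 → 0 °C; aq. NH4Cl
Reagents that add atoms: 16 geranyl phenyl sulfone, CC(C)=CCC/C(C)=C/CS(=O)(=O)c1ccccc1
Why: Homoconjugate SN2 opening of the doubly activated cyclopropane by the soft α-sulfonyl carbanion: attack at secondary C7 anti to the C1–C7 bond (held parallel to both carbonyl π systems, while quaternary C8 is closed to SN2) inverts C7, places the new chain equatorial on the six-membered ring A thus formed and releases a bridgehead C1 anion that is protonated by the more acidic α-sulfonyl C–H or on work-up.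

Step 11
Reactants: 18 ring-opened allylic sulfone
Product: 19 (1R,5S,7R,8S)-7-geranyl-4-methoxy-8-methyl-5-(3-methylbut-2-en-1-yl)-8-(4-methylpent-3-en-1-yl)bicyclo[3.3.1]non-3-ene-2,9-dione
Conditions: Pd(PPh3)4 (10 mol %), NaBH4, THF/i-PrOH, 0 → 25 °C
Reagents that add atoms: none
Why: Palladium-catalysed hydride substitution of an allylic sulfone: ionisation to the π-allylpalladium complex and hydride transfer to its less substituted terminus next to C7 should leave the trisubstituted (E)-olefin in place, while borohydride does not reduce the vinylogous ester or the C9 ketone shielded by the axial C8 methyl group; no stereocentre changes.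

Step 12
Reactants: 19 7-geranyl bicyclic dione with C1–H, 20 prenyl bromide
Product: 22 (1R,5S,7R,8S)-7-geranyl-4-methoxy-8-methyl-1,5-bis(3-methylbut-2-en-1-yl)-8-(4-methylpent-3-en-1-yl)bicyclo[3.3.1]non-3-ene-2,9-dione, via bridgehead lithio compound 21 (not isolated)
Conditions: LiN(i-Pr)2, THF, −78 °C; 20, −78 → 0 °C
Reagents that add atoms: 20 prenyl bromide, CC(C)=CCBr
Why: Regioselective bridgehead lithiation at C1, the C–H flanked by the C9 and C2 carbonyls, and SN2 alkylation with prenyl bromide, as established for 4-methoxybicyclo[3.3.1]non-3-ene-2,9-diones; a bridgehead can only be substituted from the exo side, so its configuration is fixed by the bicycle.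

Step 13
Reactants: 23 3-acetoxybenzoic acid
Product: 24 3-acetoxybenzoyl chloride
Conditions: (COCl)2, DMF (cat.), CH2Cl2, 0 → 25 °C
Reagents that add atoms: oxalyl chloride, O=C(Cl)C(Cl)=O
Why: Acid chloride formation with oxalyl chloride under catalysis by the chloroiminium salt from DMF; the aryl acetate is inert.

Step 14
Reactants: 22 1,5-diprenyl bicyclic dione, 24 3-acetoxybenzoyl chloride
Product: 26 (1S,5S,7R,8S)-3-(3-acetoxybenzoyl)-7-geranyl-4-methoxy-8-methyl-1,5-bis(3-methylbut-2-en-1-yl)-8-(4-methylpent-3-en-1-yl)bicyclo[3.3.1]non-3-ene-2,9-dione, via C3-lithio compound 25 (not isolated)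
Conditions: lithium 2,2,6,6-tetramethylpiperidide (from 2,2,6,6-tetramethylpiperidine, n-BuLi), THF, −78 °C; then transfer into 24 (2 equiv), THF, −78 °C
Reagents that add atoms: 24 3-acetoxybenzoyl chloride, CC(=O)Oc1cccc(c1)C(Cl)=O
Why: Vinylic deprotonation at C3, between the C2 carbonyl and the C4 enol ether, by the hindered lithium amide and C-acylation of the vinyllithium by inverse addition to excess acid chloride, which reacts far faster than the aryl acetate; this is the known C3 aroylation of O-methyl bicyclic triones and no stereocentre is touched.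

Step 15
Reactants: 26 O-methyl, O-acetyl protected target
Product: 27 (1S,5S,7R,8S)-7-geranyl-4-hydroxy-3-(3-hydroxybenzoyl)-8-methyl-1,5-bis(3-methylbut-2-en-1-yl)-8-(4-methylpent-3-en-1-yl)bicyclo[3.3.1]non-3-ene-2,9-dione (CNP0285073.1)
Conditions: LiOH·H2O, 1,4-dioxane/H2O, 90 °C; then 1 M HCl
Reagents that add atoms: lithium hydroxide, [Li+].[OH-]
Why: Hydroxide cleaves the vinylogous methyl ester by addition–elimination at C4 and the aryl acetate by saponification in one operation, and acidification should release the enolised β-triketone without change at C1, C5, C7 or C8.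

**Compound list**
1 | 3,5-dimethoxyphenol | COc1cc(O)cc(OC)c1 | starting material
2 | (3,5-dimethoxyphenoxy)tri(propan-2-yl)silane | COc1cc(O[Si](C(C)C)(C(C)C)C(C)C)cc(OC)c1 | intermediate
3 | geranyl bromide, (2E)-1-bromo-3,7-dimethylocta-2,6-diene | CC(C)=CCC/C(C)=C/CBr | starting material
4 | {2,6-dimethoxy-4-[tri(propan-2-yl)silyloxy]phenyl}lithium | [Li]c1c(OC)cc(O[Si](C(C)C)(C(C)C)C(C)C)cc1OC | intermediate
5 | (4-geranyl-3,5-dimethoxyphenoxy)tri(propan-2-yl)silane | CC(C)=CCC/C(C)=C/Cc1c(OC)cc(O[Si](C(C)C)(C(C)C)C(C)C)cc1OC | intermediate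
6 | 4-geranyl-3,5-dimethoxyphenol | CC(C)=CCC/C(C)=C/Cc1c(OC)cc(O)cc1OC | intermediate
7 | allyl methyl carbonate | C=CCOC(=O)OC | starting material
8 | 4-allyl-4-geranyl-3,5-dimethoxycyclohexa-2,5-dien-1-one | CC(C)=CCC/C(C)=C/CC1(CC=C)C(OC)=CC(=O)C=C1OC | intermediate
9 | rac-6-allyl-6-geranyl-5-methoxycyclohex-4-ene-1,3-dione | CC(C)=CCC/C(C)=C/CC1(CC=C)C(=O)CC(=O)C=C1OC | intermediate
10 | (6S)-6-allyl-6-geranyl-5-methoxycyclohex-4-ene-1,3-dione | CC(C)=CCC/C(C)=C/C[C@]1(CC=C)C(=O)CC(=O)C=C1OC | intermediate
11 | (6S)-6-allyl-2-diazo-6-geranyl-5-methoxycyclohex-4-ene-1,3-dione | CC(C)=CCC/C(C)=C/C[C@]1(CC=C)C(=O)C(=[N+]=[N-])C(=O)C=C1OC | intermediate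
12 | (1S,5S,7S,8S)-5-allyl-4-methoxy-8-methyl-8-(4-methylpent-3-en-1-yl)tricyclo[3.3.1.0(1,7)]non-3-ene-2,9-dione | [C@H]12C[C@]3(CC=C)C(=O)[C@]2(C(=O)C=C3OC)[C@@]1(C)CCC=C(C)C | intermediate
13 | 2-methyl-2-butene | CC=C(C)C | starting material
14 | (1S,5S,7S,8S)-4-methoxy-8-methyl-5-(3-methylbut-2-en-1-yl)-8-(4-methylpent-3-en-1-yl)tricyclo[3.3.1.0(1,7)]non-3-ene-2,9-dione | [C@H]12C[C@]3(CC=C(C)C)C(=O)[C@]2(C(=O)C=C3OC)[C@@]1(C)CCC=C(C)C | intermediate
15 | sodium benzenesulfinate | [Na+].[O-]S(=O)c1ccccc1 | starting material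
16 | geranyl phenyl sulfone | CC(C)=CCC/C(C)=C/CS(=O)(=O)c1ccccc1 | intermediate
17 | α-lithio geranyl phenyl sulfone | CC(C)=CCC/C(C)=C/C([Li])S(=O)(=O)c1ccccc1 | intermediate
18 | (1R,5S,7R,8R)-7-[(2E)-3,7-dimethyl-1-(phenylsulfonyl)octa-2,6-dien-1-yl]-4-methoxy-8-methyl-5-(3-methylbut-2-en-1-yl)-8-(4-methylpent-3-en-1-yl)bicyclo[3.3.1]non-3-ene-2,9-dione | CC(C)=CCC/C(C)=C/C([C@@H]1C[C@]2(CC=C(C)C)C(=O)[C@@H](C(=O)C=C2OC)[C@@]1(C)CCC=C(C)C)S(=O)(=O)c1ccccc1 | intermediate
19 | (1R,5S,7R,8S)-7-geranyl-4-methoxy-8-methyl-5-(3-methylbut-2-en-1-yl)-8-(4-methylpent-3-en-1-yl)bicyclo[3.3.1]non-3-ene-2,9-dione | CC(C)=CCC/C(C)=C/C[C@@H]1C[C@]2(CC=C(C)C)C(=O)[C@@H](C(=O)C=C2OC)[C@@]1(C)CCC=C(C)C | intermediate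
20 | prenyl bromide | CC(C)=CCBr | starting material
21 | 1-lithio derivative of 19 | CC(C)=CCC/C(C)=C/C[C@@H]1C[C@]2(CC=C(C)C)C(=O)[C@@]([Li])(C(=O)C=C2OC)[C@@]1(C)CCC=C(C)C | intermediate
22 | (1R,5S,7R,8S)-7-geranyl-4-methoxy-8-methyl-1,5-bis(3-methylbut-2-en-1-yl)-8-(4-methylpent-3-en-1-yl)bicyclo[3.3.1]non-3-ene-2,9-dione | CC(C)=CCC/C(C)=C/C[C@@H]1C[C@]2(CC=C(C)C)C(=O)[C@@](CC=C(C)C)(C(=O)C=C2OC)[C@@]1(C)CCC=C(C)C | intermediate
23 | 3-acetoxybenzoic acid | CC(=O)Oc1cccc(c1)C(=O)O | starting material
24 | 3-acetoxybenzoyl chloride | CC(=O)Oc1cccc(c1)C(Cl)=O | intermediate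
25 | 3-lithio derivative of 22 | CC(C)=CCC/C(C)=C/C[C@@H]1C[C@]2(CC=C(C)C)C(=O)[C@@](CC=C(C)C)(C(=O)C([Li])=C2OC)[C@@]1(C)CCC=C(C)C | intermediate
26 | (1S,5S,7R,8S)-3-(3-acetoxybenzoyl)-7-geranyl-4-methoxy-8-methyl-1,5-bis(3-methylbut-2-en-1-yl)-8-(4-methylpent-3-en-1-yl)bicyclo[3.3.1]non-3-ene-2,9-dione | CC(C)=CCC/C(C)=C/C[C@@H]1C[C@]2(CC=C(C)C)C(=O)[C@@](CC=C(C)C)(C(=O)C(C(=O)c3cccc(OC(C)=O)c3)=C2OC)[C@@]1(C)CCC=C(C)C | intermediate
27 | (1S,5S,7R,8S)-7-geranyl-4-hydroxy-3-(3-hydroxybenzoyl)-8-methyl-1,5-bis(3-methylbut-2-en-1-yl)-8-(4-methylpent-3-en-1-yl)bicyclo[3.3.1]non-3-ene-2,9-dione | CC(C)=CCC/C(C)=C/C[C@@H]1C[C@]2(CC=C(C)C)C(=O)[C@@](CC=C(C)C)(C(=O)C(C(=O)c3cccc(O)c3)=C2O)[C@@]1(C)CCC=C(C)C | target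

**Totals.** Total step count: 15. Longest linear sequence: 13 steps (steps 1–8, 10–12, 14, 15); steps 9 and 13 prepare reagents 16 and 24.

**Steps most likely to fail**

Step 10. The carbanion may add to the vinylogous ester (attack at C4 with loss of methoxide, or reversible 1,2-addition) faster than it displaces at the hindered secondary C7, or cleavage may shift to the C1–C8 bond. Fallback: set out from 14 and use a smaller, more nucleophilic sulfur-stabilised carbanion. Geranyl phenyl sulfide F1 (from 3 and PhSNa, DMF) is lithiated (n-BuLi, DABCO, THF, −78 °C) to its α-lithio derivative F2, which should open 14 in the same anti sense to the allylic sulfide adduct F3 (aq. NH4Cl quench). Chemoselective oxidation at sulfur (H2O2, (NH4)6Mo7O24, EtOH, 0 °C) then comes back to the route at 18.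

Step 7. The carbenoid may be captured by the terminal allyl olefin, or Wolff rearrangement and dimerisation may precede cyclisation. Fallback: set out from 10 and replace the diazo compound by the phenyliodonium ylide F4 (PhI(OAc)2, KOH, MeOH, 0 °C). Its Cu(acac)2-catalysed intramolecular cyclopropanation (CH2Cl2, 25 °C) is a known alternative carbene-transfer manifold, begun by attack of the most nucleophilic olefin on the iodonium centre, and should come back to the route at 12.

Step 11. Hydride may reduce the C9 ketone in competition with hydride transfer to the allylpalladium complex. Fallback: set out from 18, let the reduction run to completion with excess NaBH4 under the same palladium catalysis to the C9 carbinol F5, and re-oxidise with Dess–Martin periodinane (CH2Cl2, 25 °C), which comes back to the route at 19.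

**Further compounds**
F1 | step 10 | geranyl phenyl sulfide | CC(C)=CCC/C(C)=C/CSc1ccccc1
F2 | step 10 | α-lithio geranyl phenyl sulfide | CC(C)=CCC/C(C)=C/C([Li])Sc1ccccc1
F3 | step 10 | (1R,5S,7R,8R)-7-[(2E)-3,7-dimethyl-1-(phenylsulfanyl)octa-2,6-dien-1-yl]-4-methoxy-8-methyl-5-(3-methylbut-2-en-1-yl)-8-(4-methylpent-3-en-1-yl)bicyclo[3.3.1]non-3-ene-2,9-dione (both epimers at the sulfide carbon) | CC(C)=CCC/C(C)=C/C([C@@H]1C[C@]2(CC=C(C)C)C(=O)[C@@H](C(=O)C=C2OC)[C@@]1(C)CCC=C(C)C)Sc1ccccc1
F4 | step 7 | phenyliodonium ylide of 10 (iodonium at C1) | CC(C)=CCC/C(C)=C/C[C@]1(CC=C)C(=O)[C-]([I+]c2ccccc2)C(=O)C=C1OC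
F5 | step 11 | C9 carbinol of 19 (C9 configuration not defined, either epimer is oxidised to 19) | CC(C)=CCC/C(C)=C/C[C@@H]1C[C@]2(CC=C(C)C)C(O)[C@@H](C(=O)C=C2OC)[C@@]1(C)CCC=C(C)C
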